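**Retrosynthetic overview**

- Late bonds: the C-4 ester (Steglich coupling with the (S)-acid from the chiral pool), the C-2 carbonyl (oxidation of a methyl acetal), the C-6 vinyl group (ester → aldehyde → Wittig) and the C-6 methyl group (enolate methylation).
- Key disconnection C-4–C-5: the cyclohexane is closed by 6-endo attack of an α-pivaloyloxy radical (C-4) on the CH2 terminus (C-5) of a 2-substituted acrylate. The same radical chain first closes the oxolane (C-3–C-3a, 5-exo) from a 2-bromoallyl mixed acetal on O-1, so the ring order is oxolane, then cyclohexane.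
- Enabling feature: the ring CH2 C-5 lies between the oxygenated C-4 and the quaternary C-6, whose vinyl group is a masked carboxyl. C-5/C-6 can therefore start as CH2=C(CO2tBu), and C-4/C-3a as an enol ester double bond allylic to the C-7a carbinol, whose oxygen (O-1) carries the C-2/C-3 unit as a tether.
- The acyclic precursor (C-7 and C-7a stereocenters) comes from a syn-selective, ligand-controlled chromium 2-(alkoxycarbonyl)allylation of (E)-3-(pivaloyloxy)acrolein with a Baylis–Hillman-derived dienyl bromide.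

Key step: step 8

Remark: locants of bicyclic compounds follow octahydro-1-benzofuran numbering (O-1, C-2, C-3, C-3a, C-4 to C-7, C-7a); the acetal carbon C-2 is carried as an epimer mixture until it is oxidized, and the ligand antipode in the allylation is the one that gives the 4R carbinol (to be confirmed by MTPA ester analysis).

Step 1
Reactants: 1 2-methylidenepropane-1,3-diol
Product: 2 2-{[(tert-butyldiphenylsilyl)oxy]methyl}prop-2-en-1-ol
Conditions: NaH (1.0 equiv), THF, 0 °C; then tert-butyl(chloro)diphenylsilane (1.0 equiv), 0 °C → rt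
Reagents that add atoms: tert-butyl(chloro)diphenylsilane, CC(C)(C)[Si](Cl)(c1ccccc1)c1ccccc1
Why: Monosilylation of a symmetric diol through its monosodium alkoxide (O-silylation) should give mainly the mono ether.

Step 2
Reactants: 2 2-{[(tert-butyldiphenylsilyl)oxy]methyl}prop-2-en-1-ol
Product: 3 2-{[(tert-butyldiphenylsilyl)oxy]methyl}prop-2-enal
Conditions: MnO2 (activated, excess), CH2Cl2, rt
Reagents that add atoms: none
Why: Allylic alcohol oxidation with MnO2 should stop at the enal and leave the silyl ether untouched.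

Step 3
Reactants: 3 2-{[(tert-butyldiphenylsilyl)oxy]methyl}prop-2-enal; 4 tert-butyl prop-2-enoate
Product: 5 tert-butyl 4-{[(tert-butyldiphenylsilyl)oxy]methyl}-3-hydroxy-2-methylidenepent-4-enoate (racemic)
Conditions: DABCO (1.0 equiv), 4 (3 equiv), 1,4-dioxane/H2O 1:1, rt
Reagents that add atoms: none
Why: Morita–Baylis–Hillman reaction, in which the ammonium enolate of the acrylate adds 1,2 to the α-branched enal (itself not a competent donor); the racemic carbinol center is erased in step 4.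

Step 4
Reactants: 5 tert-butyl 4-{[(tert-butyldiphenylsilyl)oxy]methyl}-3-hydroxy-2-methylidenepent-4-enoate
Product: 6 tert-butyl (2Z)-2-(bromomethyl)-4-{[(tert-butyldiphenylsilyl)oxy]methyl}penta-2,4-dienoate
Conditions: PBr3 (0.4 equiv), Et2O, −10 → 0 °C
Reagents that add atoms: phosphorus tribromide, BrP(Br)Br
Why: Bromination of a Baylis–Hillman alcohol with allylic transposition (SN2') should give the conjugated 2-(bromomethyl)dienoate as the thermodynamically preferred Z isomer (dienyl carbon trans to the ester).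

Step 5
Reactants: 7 tetrabutylammonium (1E)-3-oxoprop-1-en-1-olate (malondialdehyde tetrabutylammonium salt)
Product: 8 (1E)-3-oxoprop-1-en-1-yl 2,2-dimethylpropanoate
Conditions: pivaloyl chloride (1.0 equiv), CH2Cl2, 0 °C → rt
Reagents that add atoms: pivaloyl chloride, CC(C)(C)C(=O)Cl
Why: O-acylation of the malondialdehyde enolate should give the (E)-enol ester, the hindered pivalate being chosen to suppress later acyl transfer.

Step 6
Reactants: 6 tert-butyl (2Z)-2-(bromomethyl)-4-{[(tert-butyldiphenylsilyl)oxy]methyl}penta-2,4-dienoate; 8 (1E)-3-oxoprop-1-en-1-yl 2,2-dimethylpropanoate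
Product: 10 tert-butyl (3S,4R,5E)-3-{3-[(tert-butyldiphenylsilyl)oxy]prop-1-en-2-yl}-6-[(2,2-dimethylpropanoyl)oxy]-4-hydroxy-2-methylidenehex-5-enoate, via trimethylsilyl ether 9 (not isolated)
Conditions: CrCl2 (10 mol %), tridentate carbazole-1,8-bis(oxazoline) ligand (12 mol %), Mn powder (2 equiv), Me3SiCl (1.5 equiv), iPr2NEt (0.3 equiv), THF, rt; then 1 M HCl, 0 °C
Reagents that add atoms: none
Why: Catalytic asymmetric Nozaki–Hiyama–Kishi 2-(alkoxycarbonyl)allylation, in which the allylchromium reacts at its central γ-carbon through a chair transition state whose Z-crotyl-type geometry gives the syn (3,4) adduct, while the chiral ligand on chromium fixes the 4R carbinol (and with it 3S); the tert-butyl ester blocks lactonization of the γ-hydroxy ester.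

Step 7
Reactants: 10 tert-butyl (3S,4R,5E)-3-{3-[(tert-butyldiphenylsilyl)oxy]prop-1-en-2-yl}-6-[(2,2-dimethylpropanoyl)oxy]-4-hydroxy-2-methylidenehex-5-enoate; 11 methoxyallene (1-methoxypropa-1,2-diene)
Product: 12 tert-butyl (3S,4R,5E)-4-[(2-bromo-1-methoxyprop-2-en-1-yl)oxy]-3-{3-[(tert-butyldiphenylsilyl)oxy]prop-1-en-2-yl}-6-[(2,2-dimethylpropanoyl)oxy]-2-methylidenehex-5-enoate (both acetal epimers)
Conditions: N-bromosuccinimide (1.3 equiv), 11 (3 equiv), CH2Cl2, −40 → −10 °C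
Reagents that add atoms: N-bromosuccinimide, BrN1C(=O)CCC1=O
Why: Haloacetalization (bromo-alkoxylation of an allenyl ether): bromine adds to the central allene carbon and the secondary alcohol traps the oxocarbenium ion, the far more nucleophilic allenyl ether in excess outcompeting the enol ester and the other alkenes.

Step 8
Reactants: 12 tert-butyl (3S,4R,5E)-4-[(2-bromo-1-methoxyprop-2-en-1-yl)oxy]-3-{3-[(tert-butyldiphenylsilyl)oxy]prop-1-en-2-yl}-6-[(2,2-dimethylpropanoyl)oxy]-2-methylidenehex-5-enoate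
Product: 13 tert-butyl (3aR,4S,7R,7aR)-7-{3-[(tert-butyldiphenylsilyl)oxy]prop-1-en-2-yl}-4-[(2,2-dimethylpropanoyl)oxy]-2-methoxy-3-methylideneoctahydro-1-benzofuran-6-carboxylate (epimers at C-2 and C-6)
Conditions: Bu3SnH (1.3 equiv) and AIBN (0.2 equiv) added over 6 h by syringe pump, benzene (0.005 M), 80 °C
Reagents that add atoms: none
Why: Bu3Sn• abstracts bromine to give the σ-vinyl radical at C-3, which closes 5-exo-trig on the enol ester carbon (future C-3a); the resulting α-pivaloyloxy radical at C-4 then closes 6-endo-trig on the CH2 terminus (C-5) of the 2-substituted acrylate, and the tertiary α-ester radical at C-6 is reduced by the stannane. The closest known reaction type is the haloacetal (Ueno–Stork) radical cyclization in its tandem form, here with a 2-bromoallyl acetal that delivers the 3-methylidene group directly. The oxolane closes in the 5-exo-trig mode and the cyclohexane in the 6-endo-trig mode. C-3a is set by the C-7a carbinol center through a chair-like 5-exo transition state with the branched C-7 chain pseudoequatorial (substituents at C-7a and C-3a trans, hence the trans ring fusion); C-4 is set in the chair-like 6-endo transition state with the pivaloyloxy group equatorial, trans to C-3; C-6 is not controlled and is cleared in step 9. The step needs 5-exo closure ahead of 1,5-hydrogen transfer and of attack on the acrylate (secured by the fast oxygen-tethered 5-exo mode and slow stannane addition), and 6-endo ahead of 5-exo closure of the second radical, secured by polarity matching of the nucleophilic α-acyloxy radical with the acrylate CH2 and by the strain of the alternative trans-fused bicyclo[3.3.0] ring.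

Step 9
Reactants: 13 tert-butyl (3aR,4S,7R,7aR)-7-{3-[(tert-butyldiphenylsilyl)oxy]prop-1-en-2-yl}-4-[(2,2-dimethylpropanoyl)oxy]-2-methoxy-3-methylideneoctahydro-1-benzofuran-6-carboxylate
Product: 15 tert-butyl (3aR,4S,6S,7S,7aR)-7-{3-[(tert-butyldiphenylsilyl)oxy]prop-1-en-2-yl}-4-[(2,2-dimethylpropanoyl)oxy]-2-methoxy-6-methyl-3-methylideneoctahydro-1-benzofuran-6-carboxylate, via lithium ester enolate 14 (not isolated)
Conditions: LiN(iPr)2 (1.3 equiv), THF, −78 → −40 °C; MeI (5 equiv), DMPU, −78 → 0 °C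
Reagents that add atoms: iodomethane, CI
Why: Ester enolate alkylation, in which the small electrophile should approach the exocyclic enolate from the equatorial direction (axial approach is opposed by the axial hydrogens at C-4 and C-7a), placing methyl trans to the C-7 side chain and the carboxylate axial, which fixes the quaternary center C-6.

Step 10
Reactants: 15 tert-butyl (3aR,4S,6S,7S,7aR)-7-{3-[(tert-butyldiphenylsilyl)oxy]prop-1-en-2-yl}-4-[(2,2-dimethylpropanoyl)oxy]-2-methoxy-6-methyl-3-methylideneoctahydro-1-benzofuran-6-carboxylate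
Product: 16 (3aR,4S,6S,7S,7aR)-7-{3-[(tert-butyldiphenylsilyl)oxy]prop-1-en-2-yl}-6-(hydroxymethyl)-2-methoxy-6-methyl-3-methylideneoctahydro-1-benzofuran-4-ol
Conditions: LiAlH4 (4 equiv), THF, 0 → 50 °C
Reagents that add atoms: none
Why: Hydride reduction should take the hindered tert-butyl ester to the primary alcohol and cleave the pivalate, while acetal, silyl ether and alkenes are inert.

Step 11
Reactants: 16 (3aR,4S,6S,7S,7aR)-7-{3-[(tert-butyldiphenylsilyl)oxy]prop-1-en-2-yl}-6-(hydroxymethyl)-2-methoxy-6-methyl-3-methylideneoctahydro-1-benzofuran-4-ol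
Product: 17 (3aR,4S,6S,7S,7aR)-7-{3-[(tert-butyldiphenylsilyl)oxy]prop-1-en-2-yl}-4-hydroxy-2-methoxy-6-methyl-3-methylideneoctahydro-1-benzofuran-6-carbaldehyde
Conditions: TEMPO (0.2 equiv), PhI(OAc)2 (1.2 equiv), NaHCO3, CH2Cl2, rt
Reagents that add atoms: none
Why: Oxoammonium (TEMPO) oxidation is selective for the primary over the secondary alcohol, and the trans-1,3 relation of the axial formyl and the equatorial hydroxyl excludes hemiacetal formation and over-oxidation.

Step 12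
Reactants: 17 (3aR,4S,6S,7S,7aR)-7-{3-[(tert-butyldiphenylsilyl)oxy]prop-1-en-2-yl}-4-hydroxy-2-methoxy-6-methyl-3-methylideneoctahydro-1-benzofuran-6-carbaldehyde
Product: 18 (3aR,4S,6R,7R,7aR)-7-{3-[(tert-butyldiphenylsilyl)oxy]prop-1-en-2-yl}-6-ethenyl-2-methoxy-6-methyl-3-methylideneoctahydro-1-benzofuran-4-ol
Conditions: Ph3PCH3Br (4 equiv), KOtBu (3.8 equiv), THF, 0 → 50 °C
Reagents that add atoms: methyltriphenylphosphonium bromide, C[P+](c1ccccc1)(c1ccccc1)c1ccccc1.[Br-]
Why: Wittig methylenation of the non-enolizable neopentyl aldehyde, with excess ylide covering the free hydroxyl, should install the vinyl group without touching any stereocenter.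

Step 13
Reactants: 19 methyl (2S)-3-hydroxy-2-methylpropanoate
Product: 20 methyl (2S)-3-[(tert-butyldiphenylsilyl)oxy]-2-methylpropanoate
Conditions: tert-butyl(chloro)diphenylsilane, imidazole, DMF, rt
Reagents that add atoms: tert-butyl(chloro)diphenylsilane, CC(C)(C)[Si](Cl)(c1ccccc1)c1ccccc1
Why: Imidazole-promoted silylation of the primary alcohol leaves the α-stereocenter untouched.

Step 14
Reactants: 20 methyl (2S)-3-[(tert-butyldiphenylsilyl)oxy]-2-methylpropanoate
Product: 21 (2S)-3-[(tert-butyldiphenylsilyl)oxy]-2-methylpropanoic acid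
Conditions: LiOH·H2O, THF/H2O, 0 °C → rt; 1 M HCl to pH 3
Reagents that add atoms: lithium hydroxide, [Li+].[OH-]
Why: Mild saponification of the methyl ester should proceed without epimerization or β-elimination.

Step 15
Reactants: 18 (3aR,4S,6R,7R,7aR)-7-{3-[(tert-butyldiphenylsilyl)oxy]prop-1-en-2-yl}-6-ethenyl-2-methoxy-6-methyl-3-methylideneoctahydro-1-benzofuran-4-ol; 21 (2S)-3-[(tert-butyldiphenylsilyl)oxy]-2-methylpropanoic acid
Product: 22 (3aR,4S,6R,7R,7aR)-7-{3-[(tert-butyldiphenylsilyl)oxy]prop-1-en-2-yl}-6-ethenyl-2-methoxy-6-methyl-3-methylideneoctahydro-1-benzofuran-4-yl (2S)-3-[(tert-butyldiphenylsilyl)oxy]-2-methylpropanoate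
Conditions: EDC·HCl (1.5 equiv), DMAP (0.3 equiv), CH2Cl2, 0 °C → rt
Reagents that add atoms: none
Why: Steglich esterification of the equatorial secondary alcohol, run cold with catalytic DMAP, should preserve the α-stereocenter of the acid.

Step 16
Reactants: 22 (3aR,4S,6R,7R,7aR)-7-{3-[(tert-butyldiphenylsilyl)oxy]prop-1-en-2-yl}-6-ethenyl-2-methoxy-6-methyl-3-methylideneoctahydro-1-benzofuran-4-yl (2S)-3-[(tert-butyldiphenylsilyl)oxy]-2-methylpropanoate
Product: 24 (3aR,4S,6R,7R,7aR)-7-{3-[(tert-butyldiphenylsilyl)oxy]prop-1-en-2-yl}-6-ethenyl-6-methyl-3-methylidene-2-oxooctahydro-1-benzofuran-4-yl (2S)-3-[(tert-butyldiphenylsilyl)oxy]-2-methylpropanoate, via lactol 23 (not isolated)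
Conditions: CrO3, H2SO4, H2O, acetone, 0 °C
Reagents that add atoms: water, O
Why: Jones oxidation, in which acid hydrolysis of the allylic methyl acetal to the lactol is followed by chromic acid oxidation to the α-methylene γ-lactone, a known conversion of 2-alkoxy-3-methylideneoxolanes that the silyl ethers and esters should survive.

Step 17
Reactants: 24 (3aR,4S,6R,7R,7aR)-7-{3-[(tert-butyldiphenylsilyl)oxy]prop-1-en-2-yl}-6-ethenyl-6-methyl-3-methylidene-2-oxooctahydro-1-benzofuran-4-yl (2S)-3-[(tert-butyldiphenylsilyl)oxy]-2-methylpropanoate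
Product: 25 (3aR,4S,6R,7R,7aR)-6-ethenyl-7-(3-hydroxyprop-1-en-2-yl)-6-methyl-3-methylidene-2-oxooctahydro-1-benzofuran-4-yl (2S)-3-hydroxy-2-methylpropanoate
Conditions: HF·pyridine, pyridine, THF, 0 °C → rt
Reagents that add atoms: none
Why: Buffered fluoride desilylation should remove both silyl ethers without conjugate addition to the α-methylene lactone or acyl migration.

**Compound list**

1 | 2-methylidenepropane-1,3-diol | C=C(CO)CO | starting material
2 | 2-{[(tert-butyldiphenylsilyl)oxy]methyl}prop-2-en-1-ol | C=C(CO)CO[Si](c1ccccc1)(c1ccccc1)C(C)(C)C | intermediate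
3 | 2-{[(tert-butyldiphenylsilyl)oxy]methyl}prop-2-enal | C=C(C=O)CO[Si](c1ccccc1)(c1ccccc1)C(C)(C)C | intermediate
4 | tert-butyl prop-2-enoate | C=CC(=O)OC(C)(C)C | starting material
5 | tert-butyl 4-{[(tert-butyldiphenylsilyl)oxy]methyl}-3-hydroxy-2-methylidenepent-4-enoate (racemic) | CC(C)(C)OC(=O)C(=C)C(O)C(=C)CO[Si](c1ccccc1)(c1ccccc1)C(C)(C)C | intermediate
6 | tert-butyl (2Z)-2-(bromomethyl)-4-{[(tert-butyldiphenylsilyl)oxy]methyl}penta-2,4-dienoate | CC(C)(C)OC(=O)/C(CBr)=C/C(=C)CO[Si](c1ccccc1)(c1ccccc1)C(C)(C)C | intermediate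
7 | tetrabutylammonium (1E)-3-oxoprop-1-en-1-olate | O=C/C=C/[O-].CCCC[N+](CCCC)(CCCC)CCCC | starting material
8 | (1E)-3-oxoprop-1-en-1-yl 2,2-dimethylpropanoate | O=C/C=C/OC(=O)C(C)(C)C | intermediate
9 | tert-butyl (3S,4R,5E)-3-{3-[(tert-butyldiphenylsilyl)oxy]prop-1-en-2-yl}-6-[(2,2-dimethylpropanoyl)oxy]-2-methylidene-4-[(trimethylsilyl)oxy]hex-5-enoate | CC(C)(C)OC(=O)C(=C)[C@@H]([C@@H](O[Si](C)(C)C)/C=C/OC(=O)C(C)(C)C)C(=C)CO[Si](c1ccccc1)(c1ccccc1)C(C)(C)C | intermediate
10 | tert-butyl (3S,4R,5E)-3-{3-[(tert-butyldiphenylsilyl)oxy]prop-1-en-2-yl}-6-[(2,2-dimethylpropanoyl)oxy]-4-hydroxy-2-methylidenehex-5-enoate | CC(C)(C)OC(=O)C(=C)[C@@H]([C@@H](O)/C=C/OC(=O)C(C)(C)C)C(=C)CO[Si](c1ccccc1)(c1ccccc1)C(C)(C)C | intermediate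
11 | methoxyallene (1-methoxypropa-1,2-diene) | COC=C=C | starting material
12 | tert-butyl (3S,4R,5E)-4-[(2-bromo-1-methoxyprop-2-en-1-yl)oxy]-3-{3-[(tert-butyldiphenylsilyl)oxy]prop-1-en-2-yl}-6-[(2,2-dimethylpropanoyl)oxy]-2-methylidenehex-5-enoate | CC(C)(C)OC(=O)C(=C)[C@@H]([C@@H](OC(OC)C(Br)=C)/C=C/OC(=O)C(C)(C)C)C(=C)CO[Si](c1ccccc1)(c1ccccc1)C(C)(C)C | intermediate
13 | tert-butyl (3aR,4S,7R,7aR)-7-{3-[(tert-butyldiphenylsilyl)oxy]prop-1-en-2-yl}-4-[(2,2-dimethylpropanoyl)oxy]-2-methoxy-3-methylideneoctahydro-1-benzofuran-6-carboxylate | CC(C)(C)OC(=O)C1C[C@H](OC(=O)C(C)(C)C)[C@H]2C(=C)C(OC)O[C@@H]2[C@H]1C(=C)CO[Si](c1ccccc1)(c1ccccc1)C(C)(C)C | intermediate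
14 | lithium ester enolate of 13 (C-6 exocyclic) | CC(C)(C)OC(O[Li])=C1C[C@H](OC(=O)C(C)(C)C)[C@H]2C(=C)C(OC)O[C@@H]2[C@H]1C(=C)CO[Si](c1ccccc1)(c1ccccc1)C(C)(C)C | intermediate
15 | tert-butyl (3aR,4S,6S,7S,7aR)-7-{3-[(tert-butyldiphenylsilyl)oxy]prop-1-en-2-yl}-4-[(2,2-dimethylpropanoyl)oxy]-2-methoxy-6-methyl-3-methylideneoctahydro-1-benzofuran-6-carboxylate | CC(C)(C)OC(=O)[C@@]1(C)C[C@H](OC(=O)C(C)(C)C)[C@H]2C(=C)C(OC)O[C@@H]2[C@H]1C(=C)CO[Si](c1ccccc1)(c1ccccc1)C(C)(C)C | intermediate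
16 | (3aR,4S,6S,7S,7aR)-7-{3-[(tert-butyldiphenylsilyl)oxy]prop-1-en-2-yl}-6-(hydroxymethyl)-2-methoxy-6-methyl-3-methylideneoctahydro-1-benzofuran-4-ol | OC[C@@]1(C)C[C@H](O)[C@H]2C(=C)C(OC)O[C@@H]2[C@H]1C(=C)CO[Si](c1ccccc1)(c1ccccc1)C(C)(C)C | intermediate
17 | (3aR,4S,6S,7S,7aR)-7-{3-[(tert-butyldiphenylsilyl)oxy]prop-1-en-2-yl}-4-hydroxy-2-methoxy-6-methyl-3-methylideneoctahydro-1-benzofuran-6-carbaldehyde | O=C[C@@]1(C)C[C@H](O)[C@H]2C(=C)C(OC)O[C@@H]2[C@H]1C(=C)CO[Si](c1ccccc1)(c1ccccc1)C(C)(C)C | intermediate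
18 | (3aR,4S,6R,7R,7aR)-7-{3-[(tert-butyldiphenylsilyl)oxy]prop-1-en-2-yl}-6-ethenyl-2-methoxy-6-methyl-3-methylideneoctahydro-1-benzofuran-4-ol | C=C[C@@]1(C)C[C@H](O)[C@H]2C(=C)C(OC)O[C@@H]2[C@H]1C(=C)CO[Si](c1ccccc1)(c1ccccc1)C(C)(C)C | intermediate
19 | methyl (2S)-3-hydroxy-2-methylpropanoate | COC(=O)[C@@H](C)CO | starting material
20 | methyl (2S)-3-[(tert-butyldiphenylsilyl)oxy]-2-methylpropanoate | COC(=O)[C@@H](C)CO[Si](c1ccccc1)(c1ccccc1)C(C)(C)C | intermediate
21 | (2S)-3-[(tert-butyldiphenylsilyl)oxy]-2-methylpropanoic acid | OC(=O)[C@@H](C)CO[Si](c1ccccc1)(c1ccccc1)C(C)(C)C | intermediate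
22 | (3aR,4S,6R,7R,7aR)-7-{3-[(tert-butyldiphenylsilyl)oxy]prop-1-en-2-yl}-6-ethenyl-2-methoxy-6-methyl-3-methylideneoctahydro-1-benzofuran-4-yl (2S)-3-[(tert-butyldiphenylsilyl)oxy]-2-methylpropanoate | C=C[C@@]1(C)C[C@H](OC(=O)[C@@H](C)CO[Si](c3ccccc3)(c3ccccc3)C(C)(C)C)[C@H]2C(=C)C(OC)O[C@@H]2[C@H]1C(=C)CO[Si](c1ccccc1)(c1ccccc1)C(C)(C)C | intermediate
23 | 2-hydroxy (lactol) analogue of 22 | C=C[C@@]1(C)C[C@H](OC(=O)[C@@H](C)CO[Si](c3ccccc3)(c3ccccc3)C(C)(C)C)[C@H]2C(=C)C(O)O[C@@H]2[C@H]1C(=C)CO[Si](c1ccccc1)(c1ccccc1)C(C)(C)C | intermediate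
24 | (3aR,4S,6R,7R,7aR)-7-{3-[(tert-butyldiphenylsilyl)oxy]prop-1-en-2-yl}-6-ethenyl-6-methyl-3-methylidene-2-oxooctahydro-1-benzofuran-4-yl (2S)-3-[(tert-butyldiphenylsilyl)oxy]-2-methylpropanoate | C=C[C@@]1(C)C[C@H](OC(=O)[C@@H](C)CO[Si](c3ccccc3)(c3ccccc3)C(C)(C)C)[C@H]2C(=C)C(=O)O[C@@H]2[C@H]1C(=C)CO[Si](c1ccccc1)(c1ccccc1)C(C)(C)C | intermediate
25 | (3aR,4S,6R,7R,7aR)-6-ethenyl-7-(3-hydroxyprop-1-en-2-yl)-6-methyl-3-methylidene-2-oxooctahydro-1-benzofuran-4-yl (2S)-3-hydroxy-2-methylpropanoate | C=C[C@@]1(C)C[C@H](OC(=O)[C@@H](C)CO)[C@H]2C(=C)C(=O)O[C@@H]2[C@H]1C(=C)CO | target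

**Step count**

Total steps: 17. Longest linear sequence: 14 (steps 1–4, 6–12, 15–17).

**Steps most likely to fail**

Step 8. The σ-vinyl radical may be diverted by 1,5-hydrogen transfer from the doubly allylic C-3 hydrogen of the hexenoate chain before the first ring closure. The fallback sets out from 10 and returns at 24; it uses a primary alkyl radical, which abstracts hydrogen far more slowly, and installs the methylidene group late.
- Alcohol 10 with N-bromosuccinimide and ethyl vinyl ether gives the 2-bromo-1-ethoxyethyl acetal F1.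
- Bu3SnH/AIBN runs the same 5-exo/6-endo sequence to the saturated bicyclic ethyl acetal F2.
- The chemistry of steps 9–12 then gives, in turn, the lithium enolate F3, the C-6 methylated ester F4, the diol F5, the hydroxy aldehyde F6 and the vinyl alcohol F7.
- Aqueous AcOH/THF gives the lactol F8, and Ag2CO3 on Celite (selective for a lactol over a secondary alcohol) gives the hydroxy lactone F9.
- LiN(iPr)2 (2.5 equiv) gives the dilithio alkoxide enolate F10, CH2=NMe2+ I− gives the Mannich base F11, MeI gives the methiodide F12, and NaHCO3 gives the α-methylene hydroxy lactone F13.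
- Esterification of F13 with 21 (EDC·HCl, DMAP) gives 24.

Step 9. Methyl iodide may enter the enolate from the axial instead of the equatorial face, which would give the C-6 epimer. The fallback sets out from 13 (through enolate 14) and returns at 18; it uses the same facial bias with the roles of the two C-6 substituents exchanged.
- Enolate 14 is trapped with acetaldehyde to give the aldol adduct F14, whose 1-hydroxyethyl group sits on the face the electrophile prefers.
- Dehydration with methyl N-(triethylammoniosulfonyl)carbamate gives the C-6 vinyl ester F15.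
- LiAlH4 gives the diol F16.
- TsCl/pyridine at the primary hydroxyl gives the tosylate F17.
- LiEt3BH reduces the neopentyl tosylate to the methyl group and gives 18.

Step 6. Catalyst turnover and enantiofacial control may be poor with the conjugated, weakly electrophilic aldehyde. The fallback sets out from 6 and 8 and returns at 10.
- An indium-mediated Barbier allylation (In powder, THF/H2O, rt), syn-selective through the same Z-crotyl-type chair, gives 10 together with its enantiomer, the (3R,4S) alcohol F18.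
- The racemate is resolved by preparative chromatography on a chiral stationary phase to give 10.

**Further compounds**

F1 | step 8 | tert-butyl (3S,4R,5E)-4-(2-bromo-1-ethoxyethoxy)-3-{3-[(tert-butyldiphenylsilyl)oxy]prop-1-en-2-yl}-6-[(2,2-dimethylpropanoyl)oxy]-2-methylidenehex-5-enoate | CC(C)(C)OC(=O)C(=C)[C@@H]([C@@H](OC(CBr)OCC)/C=C/OC(=O)C(C)(C)C)C(=C)CO[Si](c1ccccc1)(c1ccccc1)C(C)(C)C
F2 | step 8 | 2-ethoxy analogue of 13 without the 3-methylidene group | CC(C)(C)OC(=O)C1C[C@H](OC(=O)C(C)(C)C)[C@H]2CC(OCC)O[C@@H]2[C@H]1C(=C)CO[Si](c1ccccc1)(c1ccccc1)C(C)(C)C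
F3 | step 8 | lithium ester enolate of F2 | CC(C)(C)OC(O[Li])=C1C[C@H](OC(=O)C(C)(C)C)[C@H]2CC(OCC)O[C@@H]2[C@H]1C(=C)CO[Si](c1ccccc1)(c1ccccc1)C(C)(C)C
F4 | step 8 | 2-ethoxy analogue of 15 without the 3-methylidene group | CC(C)(C)OC(=O)[C@@]1(C)C[C@H](OC(=O)C(C)(C)C)[C@H]2CC(OCC)O[C@@H]2[C@H]1C(=C)CO[Si](c1ccccc1)(c1ccccc1)C(C)(C)C
F5 | step 8 | 2-ethoxy analogue of 16 without the 3-methylidene group | OC[C@@]1(C)C[C@H](O)[C@H]2CC(OCC)O[C@@H]2[C@H]1C(=C)CO[Si](c1ccccc1)(c1ccccc1)C(C)(C)C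
F6 | step 8 | 2-ethoxy analogue of 17 without the 3-methylidene group | O=C[C@@]1(C)C[C@H](O)[C@H]2CC(OCC)O[C@@H]2[C@H]1C(=C)CO[Si](c1ccccc1)(c1ccccc1)C(C)(C)C
F7 | step 8 | 2-ethoxy analogue of 18 without the 3-methylidene group | C=C[C@@]1(C)C[C@H](O)[C@H]2CC(OCC)O[C@@H]2[C@H]1C(=C)CO[Si](c1ccccc1)(c1ccccc1)C(C)(C)C
F8 | step 8 | lactol (2-hydroxy) from F7 | C=C[C@@]1(C)C[C@H](O)[C@H]2CC(O)O[C@@H]2[C@H]1C(=C)CO[Si](c1ccccc1)(c1ccccc1)C(C)(C)C
F9 | step 8 | (3aR,4S,6R,7R,7aR)-7-{3-[(tert-butyldiphenylsilyl)oxy]prop-1-en-2-yl}-6-ethenyl-4-hydroxy-6-methylhexahydro-1-benzofuran-2(3H)-one | C=C[C@@]1(C)C[C@H](O)[C@H]2CC(=O)O[C@@H]2[C@H]1C(=C)CO[Si](c1ccccc1)(c1ccccc1)C(C)(C)C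
F10 | step 8 | dilithio alkoxide enolate of F9 | C=C[C@@]1(C)C[C@H](O[Li])[C@H]2C=C(O[Li])O[C@@H]2[C@H]1C(=C)CO[Si](c1ccccc1)(c1ccccc1)C(C)(C)C
F11 | step 8 | 3-[(dimethylamino)methyl] derivative of F9 | C=C[C@@]1(C)C[C@H](O)[C@H]2C(CN(C)C)C(=O)O[C@@H]2[C@H]1C(=C)CO[Si](c1ccccc1)(c1ccccc1)C(C)(C)C
F12 | step 8 | trimethylammonium iodide (methiodide) of F11 | C=C[C@@]1(C)C[C@H](O)[C@H]2C(C[N+](C)(C)C)C(=O)O[C@@H]2[C@H]1C(=C)CO[Si](c1ccccc1)(c1ccccc1)C(C)(C)C.[I-]
F13 | step 8 | (3aR,4S,6R,7R,7aR)-7-{3-[(tert-butyldiphenylsilyl)oxy]prop-1-en-2-yl}-6-ethenyl-4-hydroxy-6-methyl-3-methylidenehexahydro-1-benzofuran-2(3H)-one | C=C[C@@]1(C)C[C@H](O)[C@H]2C(=C)C(=O)O[C@@H]2[C@H]1C(=C)CO[Si](c1ccccc1)(c1ccccc1)C(C)(C)C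
F14 | step 9 | 6-(1-hydroxyethyl) analogue of 15 in place of 6-methyl (carbinol epimers) | CC(O)[C@@]1(C(=O)OC(C)(C)C)C[C@H](OC(=O)C(C)(C)C)[C@H]2C(=C)C(OC)O[C@@H]2[C@H]1C(=C)CO[Si](c1ccccc1)(c1ccccc1)C(C)(C)C
F15 | step 9 | 6-ethenyl analogue of 15 in place of 6-methyl | C=C[C@@]1(C(=O)OC(C)(C)C)C[C@H](OC(=O)C(C)(C)C)[C@H]2C(=C)C(OC)O[C@@H]2[C@H]1C(=C)CO[Si](c1ccccc1)(c1ccccc1)C(C)(C)C
F16 | step 9 | 6-ethenyl-6-(hydroxymethyl) diol (hydroxymethyl in place of the methyl group of 18) | C=C[C@@]1(CO)C[C@H](O)[C@H]2C(=C)C(OC)O[C@@H]2[C@H]1C(=C)CO[Si](c1ccccc1)(c1ccccc1)C(C)(C)C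
F17 | step 9 | primary 4-methylbenzenesulfonate of F16 | C=C[C@@]1(COS(=O)(=O)c3ccc(C)cc3)C[C@H](O)[C@H]2C(=C)C(OC)O[C@@H]2[C@H]1C(=C)CO[Si](c1ccccc1)(c1ccccc1)C(C)(C)C
F18 | step 6 | tert-butyl (3R,4S,5E)-3-{3-[(tert-butyldiphenylsilyl)oxy]prop-1-en-2-yl}-6-[(2,2-dimethylpropanoyl)oxy]-4-hydroxy-2-methylidenehex-5-enoate (enantiomer of 10) | CC(C)(C)OC(=O)C(=C)[C@H]([C@H](O)/C=C/OC(=O)C(C)(C)C)C(=C)CO[Si](c1ccccc1)(c1ccccc1)C(C)(C)C
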